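**Plan**

- Numbering follows squalene (chain C2–C23, methyls on C2, C6, C10, C15, C19, C23). Ring A is the 3-hydroxyoxepane (O, C2–C7), ring B the left cyclohexane (C6–C11), ring C the right cyclohexane (C14–C19), ring D the oxepan-3-one (O, C18–C23).
- Retrosynthetic cuts, in order: the O–C2 bond of ring A (C2 and C3 oxygens traced back to a C2=C3 alkene); the two tertiary acetates; C10–CH3; the C12–C13 link; rings C and D together (C14–C19 and O–C23); ring B (C6–C11).
- Forward order: ring B by epoxide/β-keto ester closure (step 4); rings D and C in one diepoxide cascade (step 9); union of the halves at C12–C13 (step 12); ring A last (step 17).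
- Stereochemistry: C6/C7 come from a Sharpless epoxide and C18/C19/C22 from a Shi diepoxide (inversion at the quaternary carbon, retention at the carbinol carbon). C14, C15, C11 and C10 follow by substrate control. C3 is set by catalyst-controlled epoxidation.
- Enabling feature: the equatorial C7 hydroxyl of ring B lies five atoms from C2, the only tertiary carbon of the C2–C3 epoxide, so acid opens the epoxide at C2 and leaves the C3 oxygen as the free hydroxyl.

Key step: step 17

Remark (assumption): the enantiomer of the usual Shi ketone, 1,2:4,5-di-O-isopropylidene-β-L-erythro-2,3-hexodiulo-2,6-pyranose (made from L-sorbose), is taken as an available catalyst; (2E,6E)-farnesyl acetate is taken as a commercial single isomer.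

**Route**

Step 1
Reactants: 1 geraniol
Product: 2 (2S,3S)-2,3-epoxygeraniol
Conditions: Ti(OiPr)4 (5 mol%), L-(+)-diethyl tartrate (6 mol%), t-BuOOH, 4 Å molecular sieves, CH2Cl2, −20 °C
Reagents that add atoms: tert-butyl hydroperoxide, CC(C)(C)OO
Why: Sharpless asymmetric epoxidation should epoxidise only the allylic alcohol alkene, the L-(+)-tartrate ligand setting the (2S,3S) epoxide that later becomes C7 and C6.

Step 2
Reactants: 2 (2S,3S)-2,3-epoxygeraniol
Product: 3 (2R,3S)-2-(iodomethyl)-3-methyl-3-(4-methylpent-3-en-1-yl)oxirane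
Conditions: I2, PPh3, imidazole, Et2O–MeCN, 0 °C
Reagents that add atoms: iodine, II
Why: Appel-type iodination should displace the activated primary hydroxyl by SN2 without touching the epoxide or its two stereocentres.

Step 3
Reactants: 3 (2R,3S)-2-(iodomethyl)-3-methyl-3-(4-methylpent-3-en-1-yl)oxirane, 4 methyl acetoacetate
Product: 6 methyl 5-[(2S,3S)-3-methyl-3-(4-methylpent-3-en-1-yl)oxiran-2-yl]-3-oxopentanoate, via methyl acetoacetate dianion 5 (not isolated)
Conditions: 4, NaH, THF, 0 °C; n-BuLi, 0 °C; then 3, 0 °C to rt; aqueous work-up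
Reagents that add atoms: none
Why: Dianion alkylation of a β-keto ester should take place at the more basic terminal carbanion, which displaces the primary iodide (SN2) and so adds C9–C12 with the nucleophilic carbon C11 already defined.

Step 4
Reactants: 6 methyl 5-[(2S,3S)-3-methyl-3-(4-methylpent-3-en-1-yl)oxiran-2-yl]-3-oxopentanoate
Product: 7 methyl (1S,2S,3S)-3-hydroxy-2-methyl-2-(4-methylpent-3-en-1-yl)-6-oxocyclohexane-1-carboxylate
Conditions: SnCl4, CH2Cl2, −78 to −30 °C
Reagents that add atoms: none
Why: Epoxide-initiated cationic cyclisation terminated by a β-keto ester should form ring B, the tin-chelated enol carbon C11 attacking the tertiary epoxide carbon C6 with inversion through a chair while C7 keeps its oxygen, so that the 7-OH is equatorial, the C6 methyl axial and the epimerisable ester equatorial.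

Step 5
Reactants: 7 methyl (1S,2S,3S)-3-hydroxy-2-methyl-2-(4-methylpent-3-en-1-yl)-6-oxocyclohexane-1-carboxylate
Product: 8 methyl (1S,2S,3S)-3-[(tert-butyldimethylsilyl)oxy]-2-methyl-2-(4-methylpent-3-en-1-yl)-6-oxocyclohexane-1-carboxylate
Conditions: t-BuMe2SiCl, imidazole, DMF, 40 °C
Reagents that add atoms: tert-butyldimethylsilyl chloride, CC(C)(C)[Si](C)(C)Cl
Why: Silylation of the equatorial secondary hydroxyl should mask C7–OH through the hydride, oxidation and acylation steps that follow.

Step 6
Reactants: 8 methyl (1S,2S,3S)-3-[(tert-butyldimethylsilyl)oxy]-2-methyl-2-(4-methylpent-3-en-1-yl)-6-oxocyclohexane-1-carboxylate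
Product: 11 (3S,4S)-4-[(tert-butyldimethylsilyl)oxy]-3-methyl-3-(4-methylpent-3-en-1-yl)-2-methylidenecyclohexan-1-ol (both C1 epimers), via sodium enolate 9 (not isolated), via enone 10 (not isolated)
Conditions: NaH, DME, 0 °C to rt; LiAlH4, reflux; aqueous work-up
Reagents that add atoms: none
Why: Hydride reduction of a β-keto ester enolate should reduce the ester carbon to the aldehyde level, eliminate the aluminate oxygen to the α-methylene ketone and reduce that 1,2 in the flask, turning the ester carbon into C12 as an exocyclic methylene (the C10 carbinol configuration is immaterial).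

Step 7
Reactants: 11 (3S,4S)-4-[(tert-butyldimethylsilyl)oxy]-3-methyl-3-(4-methylpent-3-en-1-yl)-2-methylidenecyclohexan-1-ol
Product: 10 (3S,4S)-4-[(tert-butyldimethylsilyl)oxy]-3-methyl-3-(4-methylpent-3-en-1-yl)-2-methylidenecyclohexan-1-one
Conditions: Dess–Martin periodinane, CH2Cl2, 0 °C to rt
Reagents that add atoms: none
Why: Oxidation of the allylic alcohol should give the α-methylene ketone whose CH2 terminus is C12, the acceptor carbon for the union.

Step 8
Reactants: 12 (2E,6E)-farnesyl acetate
Product: 14 (2E,6S,7S,10S)-6,7:10,11-diepoxy-3,7,11-trimethyldodec-2-en-1-ol, via diepoxy acetate 13 (not isolated)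
Conditions: 1,2:4,5-di-O-isopropylidene-β-L-erythro-2,3-hexodiulo-2,6-pyranose (30 mol%), KHSO5 (as 2KHSO5·KHSO4·K2SO4), K2CO3, Bu4NHSO4, MeCN–CH2(OMe)2–aqueous Na2B4O7 buffer, 0 °C; then K2CO3 (cat.), MeOH, rt
Reagents that add atoms: potassium peroxymonosulfate, [K+].[O-]S(=O)(=O)OO
Why: Shi epoxidation should epoxidise the two electron-rich trisubstituted alkenes with catalyst-controlled facial selectivity (the L-fructose-derived ketone giving the 6S,7S,10S series) while the 2,3-alkene is deactivated by the allylic acetate, which is then removed by methanolysis.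

Step 9
Reactants: 14 (2E,6S,7S,10S)-6,7:10,11-diepoxy-3,7,11-trimethyldodec-2-en-1-ol
Product: 17 (3S,5aS,6R,9aS)-6-(hydroxymethyl)-2,2,5a-trimethyl-7-methylidenedecahydro-1-benzoxepin-3-ol, via silyl ether 15 (not isolated), via bis-silyl ether 16 (not isolated)
Conditions: Me3SiOTf (2.3 equiv), 2,6-di-tert-butyl-4-methylpyridine, CH2Cl2, −78 °C; then K2CO3, MeOH, 0 °C
Reagents that add atoms: none
Why: In this silyl-triflate-promoted oxa-/carbacyclisation cascade of a 1,5-diepoxide, the silylated terminal epoxide should be opened at its tertiary carbon C23 by the internal epoxide oxygen (ring D) and the resulting epoxonium ion at C19, with inversion through a chair, by C14 of the E-alkene (ring C, trans fusion, C13 equatorial), the C15 cation then losing a methyl proton to the hindered base (any C15=C16 isomer converges in step 10).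

Step 10
Reactants: 17 (3S,5aS,6R,9aS)-6-(hydroxymethyl)-2,2,5a-trimethyl-7-methylidenedecahydro-1-benzoxepin-3-ol
Product: 18 (3S,5aS,6R,7S,9aS)-6-(hydroxymethyl)-2,2,5a,7-tetramethyldecahydro-1-benzoxepine-3,7-diol
Conditions: Co(acac)2 (cat.), PhSiH3, O2 (1 atm), THF, rt
Reagents that add atoms: dioxygen, O=O
Why: Mukaiyama hydration should deliver a hydrogen atom to the alkene terminus and let the tertiary C15 radical capture O2 from the equatorial side, the axial side being shielded by the syn-axial C19 methyl, which gives the equatorial hydroxyl and axial methyl (15S).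

Step 11
Reactants: 18 (3S,5aS,6R,7S,9aS)-6-(hydroxymethyl)-2,2,5a,7-tetramethyldecahydro-1-benzoxepine-3,7-diol
Product: 19 (3S,5aS,6S,7S,9aS)-6-(iodomethyl)-2,2,5a,7-tetramethyldecahydro-1-benzoxepine-3,7-diol
Conditions: I2, PPh3, imidazole, toluene–MeCN, 0 °C to rt
Reagents that add atoms: iodine, II
Why: Appel-type iodination should convert only the primary C13 hydroxyl, since the tertiary C15 hydroxyl and the neopentyl-like secondary C22 hydroxyl cannot undergo SN2 displacement at a useful rate.

Step 12
Reactants: 19 (3S,5aS,6S,7S,9aS)-6-(iodomethyl)-2,2,5a,7-tetramethyldecahydro-1-benzoxepine-3,7-diol, 10 (3S,4S)-4-[(tert-butyldimethylsilyl)oxy]-3-methyl-3-(4-methylpent-3-en-1-yl)-2-methylidenecyclohexan-1-one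
Product: 20 union ketone (C10 ketone of ring B joined through C12–C13 to C14 of the ring C/D diol; 6S,7S,11S,14S,15S,18S,19S,22S)
Conditions: 10 (1.5 equiv), Bu3SnH (slow addition), 2,2′-azobis(2-methylpropionitrile) (cat.), benzene, 80 °C; then 1,8-diazabicyclo[5.4.0]undec-7-ene (cat.), CH2Cl2, rt
Reagents that add atoms: none
Why: In this Giese reaction the primary C13 radical from the iodide should add to the unhindered CH2 terminus (C12) of the α-methylene ketone, and the tertiary α-keto radical should take hydrogen from the stannane faster than it can close onto the prenyl side chain (a closure that would build two adjacent quaternary carbons), base equilibration then placing the new chain equatorial at C11 (H11 anti to the C6 methyl).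

Step 13
Reactants: 20 union ketone
Product: 21 triol (as 20, with C10 a tertiary carbinol, 10R, hydroxyl axial and cis to the C6 methyl)
Conditions: MeMgBr (excess), THF, −40 to 0 °C
Reagents that add atoms: methylmagnesium bromide, C[Mg]Br
Why: Grignard addition should occur along the equatorial trajectory because the axial face of C10 is blocked by the syn-axial C6 methyl, giving the axial hydroxyl and equatorial methyl, while the two free hydroxyls of the right half are merely deprotonated.

Step 14
Reactants: 21 triol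
Product: 22 keto diol (as 21, with C22 oxidised to the ring D ketone)
Conditions: Dess–Martin periodinane, CH2Cl2, rt
Reagents that add atoms: none
Why: Only the secondary C22 hydroxyl can be oxidised, the C10 and C15 hydroxyls being tertiary and the C7 hydroxyl silylated.

Step 15
Reactants: 22 keto diol
Product: 23 diacetate (10,15-di-O-acetyl derivative of 22)
Conditions: Ac2O, 4-(dimethylamino)pyridine, Et3N, 1,2-dichloroethane, 60 °C
Reagents that add atoms: acetic anhydride, CC(=O)OC(C)=O
Why: Nucleophilic-catalysed acylation under forcing conditions should esterify both tertiary alcohols in one operation, with no other free hydroxyl present and no bond to a stereocentre broken.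

Step 16
Reactants: 23 diacetate
Product: 24 hydroxy alkene (23 without the silyl group; free equatorial 7-OH)
Conditions: HF·pyridine, THF, 0 °C to rt
Reagents that add atoms: none
Why: Fluoride-mediated desilylation should free the C7 hydroxyl without affecting the tertiary acetates, the ketone or the alkene.

Step 17
Reactants: 24 hydroxy alkene
Product: 26 target CNP0298533.1, via epoxide 25 (not isolated)
Conditions: 1,2:4,5-di-O-isopropylidene-β-L-erythro-2,3-hexodiulo-2,6-pyranose (30 mol%), KHSO5 (as 2KHSO5·KHSO4·K2SO4), K2CO3, Bu4NHSO4, MeCN–CH2(OMe)2–aqueous Na2B4O7 buffer, 0 °C; then crude epoxide, (+)-camphor-10-sulfonic acid (10 mol%), CH2Cl2, −20 to 0 °C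
Reagents that add atoms: potassium peroxymonosulfate, [K+].[O-]S(=O)(=O)OO
Why: The dioxirane formed in situ from the L-fructose-derived ketone and KHSO5 should transfer oxygen to the C2=C3 alkene, the only electron-rich alkene left, to give the (3S)-epoxide 25; the sulfonic acid then protonates the epoxide and the equatorial C7 hydroxyl of ring B attacks C2 opposite the breaking C2–O bond, so that the O–C2 bond of ring A forms and the former epoxide oxygen stays on C3 as the free hydroxyl. The closest known reaction type is Shi epoxidation of a trisubstituted alkene followed by acid-catalysed intramolecular opening of the trisubstituted epoxide by a hydroxyl at its more substituted carbon, the classical entry to 2,2-dialkyloxepan-3-ols. Ring A closes in the 7-endo-tet mode. C3 is the only new stereocentre: it is set by the catalyst (reagent control, same sense as the epoxides of step 8) and passes through the closure unchanged because the C3–O bond is never broken, while the trans fusion of rings A and B follows from the fixed configurations of C6 and C7. The step needs attack at C2 and not at C3 (which would give a six-membered ether): C2 carries two methyl groups and most of the positive charge of the protonated epoxide in a non-nucleophilic solvent, C3 is a secondary carbon next to that centre, and the quaternary C6 keeps the side chain folded towards the hydroxyl. Chemoselectivity should not be at issue, since the ring D ketone and the two tertiary acetates are inert to the dioxirane at 0 °C and to the catalytic acid.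

**Compound list**

1 | geraniol, (2E)-3,7-dimethylocta-2,6-dien-1-ol | CC(C)=CCC/C(C)=C/CO | starting material
2 | (2S,3S)-2,3-epoxygeraniol | OC[C@@H]1O[C@@]1(C)CCC=C(C)C | intermediate
3 | (2R,3S)-2-(iodomethyl)-3-methyl-3-(4-methylpent-3-en-1-yl)oxirane | IC[C@@H]1O[C@@]1(C)CCC=C(C)C | intermediate
4 | methyl acetoacetate | COC(=O)CC(C)=O | starting material
5 | sodium lithium dianion of methyl acetoacetate | [Na+].[Li+].[CH2-]C(=O)[CH-]C(=O)OC | intermediate
6 | methyl 5-[(2S,3S)-3-methyl-3-(4-methylpent-3-en-1-yl)oxiran-2-yl]-3-oxopentanoate | COC(=O)CC(=O)CC[C@@H]1O[C@@]1(C)CCC=C(C)C | intermediate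
7 | methyl (1S,2S,3S)-3-hydroxy-2-methyl-2-(4-methylpent-3-en-1-yl)-6-oxocyclohexane-1-carboxylate (ring B) | COC(=O)[C@@H]1C(=O)CC[C@H](O)[C@@]1(C)CCC=C(C)C | intermediate
8 | methyl (1S,2S,3S)-3-[(tert-butyldimethylsilyl)oxy]-2-methyl-2-(4-methylpent-3-en-1-yl)-6-oxocyclohexane-1-carboxylate | COC(=O)[C@@H]1C(=O)CC[C@H](O[Si](C)(C)C(C)(C)C)[C@@]1(C)CCC=C(C)C | intermediate
9 | sodium enolate of 8 | [Na+].COC(=O)C1=C([O-])CC[C@H](O[Si](C)(C)C(C)(C)C)[C@@]1(C)CCC=C(C)C | intermediate
10 | (3S,4S)-4-[(tert-butyldimethylsilyl)oxy]-3-methyl-3-(4-methylpent-3-en-1-yl)-2-methylidenecyclohexan-1-one | C=C1C(=O)CC[C@H](O[Si](C)(C)C(C)(C)C)[C@@]1(C)CCC=C(C)C | intermediate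
11 | (3S,4S)-4-[(tert-butyldimethylsilyl)oxy]-3-methyl-3-(4-methylpent-3-en-1-yl)-2-methylidenecyclohexan-1-ol (C1 epimers) | C=C1C(O)CC[C@H](O[Si](C)(C)C(C)(C)C)[C@@]1(C)CCC=C(C)C | intermediate
12 | (2E,6E)-farnesyl acetate | CC(C)=CCC/C(C)=C/CC/C(C)=C/COC(C)=O | starting material
13 | (2E,6S,7S,10S)-6,7:10,11-diepoxy-3,7,11-trimethyldodec-2-en-1-yl acetate | CC(=O)OC/C=C(\C)CC[C@@H]1O[C@@]1(C)CC[C@@H]1OC1(C)C | intermediate
14 | (2E,6S,7S,10S)-6,7:10,11-diepoxy-3,7,11-trimethyldodec-2-en-1-ol | OC/C=C(\C)CC[C@@H]1O[C@@]1(C)CC[C@@H]1OC1(C)C | intermediate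
15 | trimethylsilyl ether of 14 | C[Si](C)(C)OC/C=C(\C)CC[C@@H]1O[C@@]1(C)CC[C@@H]1OC1(C)C | intermediate
16 | bis(trimethylsilyl) ether of 17 | C[Si](C)(C)OC[C@@H]1C(=C)CC[C@@H]2OC(C)(C)[C@@H](O[Si](C)(C)C)CC[C@@]12C | intermediate
17 | (3S,5aS,6R,9aS)-6-(hydroxymethyl)-2,2,5a-trimethyl-7-methylidenedecahydro-1-benzoxepin-3-ol (rings C and D, trans-fused) | OC[C@@H]1C(=C)CC[C@@H]2OC(C)(C)[C@@H](O)CC[C@@]12C | intermediate
18 | (3S,5aS,6R,7S,9aS)-6-(hydroxymethyl)-2,2,5a,7-tetramethyldecahydro-1-benzoxepine-3,7-diol | OC[C@@H]1[C@@](C)(O)CC[C@@H]2OC(C)(C)[C@@H](O)CC[C@@]12C | intermediate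
19 | (3S,5aS,6S,7S,9aS)-6-(iodomethyl)-2,2,5a,7-tetramethyldecahydro-1-benzoxepine-3,7-diol | IC[C@@H]1[C@@](C)(O)CC[C@@H]2OC(C)(C)[C@@H](O)CC[C@@]12C | intermediate
20 | union ketone: ring B cyclohexanone (C10=O, 7-OTBS, C6 methyl and 4-methylpent-3-enyl, H11 axial) linked by C12–C13 to C14 of the ring C/D diol (15-OH, 22-OH); 6S,7S,11S,14S,15S,18S,19S,22S | CC(C)=CCC[C@]1(C)[C@@H](O[Si](C)(C)C(C)(C)C)CCC(=O)[C@H]1CC[C@@H]1[C@@](C)(O)CC[C@@H]2OC(C)(C)[C@@H](O)CC[C@@]12C | intermediate
21 | triol: 20 with C10 as tertiary carbinol (10R, OH axial, CH3 equatorial) | CC(C)=CCC[C@]1(C)[C@@H](O[Si](C)(C)C(C)(C)C)CC[C@@](C)(O)[C@H]1CC[C@@H]1[C@@](C)(O)CC[C@@H]2OC(C)(C)[C@@H](O)CC[C@@]12C | intermediate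
22 | keto diol: 21 with the C22 ketone of ring D | CC(C)=CCC[C@]1(C)[C@@H](O[Si](C)(C)C(C)(C)C)CC[C@@](C)(O)[C@H]1CC[C@@H]1[C@@](C)(O)CC[C@@H]2OC(C)(C)C(=O)CC[C@@]12C | intermediate
23 | diacetate: 10,15-di-O-acetyl derivative of 22 | CC(C)=CCC[C@]1(C)[C@@H](O[Si](C)(C)C(C)(C)C)CC[C@@](C)(OC(C)=O)[C@H]1CC[C@@H]1[C@@](C)(OC(C)=O)CC[C@@H]2OC(C)(C)C(=O)CC[C@@]12C | intermediate
24 | hydroxy alkene: 23 with free 7-OH | CC(C)=CCC[C@]1(C)[C@@H](O)CC[C@@](C)(OC(C)=O)[C@H]1CC[C@@H]1[C@@](C)(OC(C)=O)CC[C@@H]2OC(C)(C)C(=O)CC[C@@]12C | intermediate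
25 | (3S)-2,3-epoxide of 24 | CC1(C)O[C@H]1CC[C@]1(C)[C@@H](O)CC[C@@](C)(OC(C)=O)[C@H]1CC[C@@H]1[C@@](C)(OC(C)=O)CC[C@@H]2OC(C)(C)C(=O)CC[C@@]12C | intermediate
26 | CNP0298533.1 (3S,6S,7S,10R,11S,14S,15S,18S,19S) | CC(=O)O[C@]1(C)CC[C@@H]2OC(C)(C)[C@@H](O)CC[C@@]2(C)[C@@H]1CC[C@H]1[C@]2(C)CCC(=O)C(C)(C)O[C@H]2CC[C@]1(C)OC(C)=O | target

**Step count and risks**

Total step count: 17. Longest linear sequence: 13 steps (steps 1–7, then 12–17).

Steps most likely to fail:

Step 9. The C15 cation formed after the carbocyclisation may be quenched in the wrong way (loss of the C14 proton, or capture by the neighbouring silyloxy group), or the internal epoxide may be activated first and rearrange by hydride shift. The fallback builds the right half from the ring-B type keto ester 7, which already has the configuration needed at C19 and C18. Takai–Lombardo methylenation (Zn, CH2Br2, TiCl4, THF) of its ketone should give methyl (1R,2S,3S)-3-hydroxy-2-methyl-2-(4-methylpent-3-en-1-yl)-6-methylidenecyclohexane-1-carboxylate F2. Epoxidation of the prenyl alkene under the conditions of step 17 should give the hydroxy epoxide F3, which is closed with catalytic (+)-camphor-10-sulfonic acid to methyl (3S,5aS,6R,9aS)-3-hydroxy-2,2,5a-trimethyl-7-methylidenedecahydro-1-benzoxepine-6-carboxylate F4. Reduction of the ester with LiAlH4 returns to the route at diol 17.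

Step 4. The chelated enol may alkylate on oxygen (a bicyclic enol ether), or the Lewis-acid-activated epoxide may rearrange to a ketone before the C–C bond forms. The fallback sets out from 6: silylation (t-BuMe2SiOTf, Et3N) should give the silyl enol ether methyl (2Z)-3-[(tert-butyldimethylsilyl)oxy]-5-[(2S,3S)-3-methyl-3-(4-methylpent-3-en-1-yl)oxiran-2-yl]pent-2-enoate F1. The ring is then closed in the Mukaiyama manner with catalytic t-BuMe2SiOTf and 2,6-di-tert-butyl-4-methylpyridine at −78 °C. The capped enol oxygen can no longer alkylate, carbon attacks C6, and the silyl group is passed to the C7 oxygen, so the route is rejoined at silyl ether 8 and step 5 is skipped.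

Step 17. The hydroxyl may open the epoxide at the secondary carbon C3, giving a six-membered ether with a 2-hydroxypropan-2-yl side chain; this is favoured whenever the transition state is tight and hydrogen-bonded. The fallback closes ring A before the silyl group is removed, with an ether oxygen as nucleophile. Compound 23 is epoxidised under the conditions of step 17 to the epoxy silyl ether F5. Me3SiOTf with 2,6-di-tert-butyl-4-methylpyridine in CH2Cl2 at −78 °C silylates the epoxide oxygen; the C7 silyl ether oxygen attacks the cation-like C2, and the silyloxonium ion sheds its tert-butyldimethylsilyl group to give the 3-O-trimethylsilyl ether of the target F6. Brief methanolysis (K2CO3 cat., MeOH, 0 °C) returns to the route at 26.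

Further compounds
F1 | step 4 | methyl (2Z)-3-[(tert-butyldimethylsilyl)oxy]-5-[(2S,3S)-3-methyl-3-(4-methylpent-3-en-1-yl)oxiran-2-yl]pent-2-enoate | COC(=O)/C=C(\O[Si](C)(C)C(C)(C)C)CC[C@@H]1O[C@@]1(C)CCC=C(C)C
F2 | step 9 | methyl (1R,2S,3S)-3-hydroxy-2-methyl-2-(4-methylpent-3-en-1-yl)-6-methylidenecyclohexane-1-carboxylate | COC(=O)[C@@H]1C(=C)CC[C@H](O)[C@@]1(C)CCC=C(C)C
F3 | step 9 | methyl (1R,2S,3S)-2-{2-[(2S)-3,3-dimethyloxiran-2-yl]ethyl}-3-hydroxy-2-methyl-6-methylidenecyclohexane-1-carboxylate | COC(=O)[C@@H]1C(=C)CC[C@H](O)[C@@]1(C)CC[C@@H]1OC1(C)C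
F4 | step 9 | methyl (3S,5aS,6R,9aS)-3-hydroxy-2,2,5a-trimethyl-7-methylidenedecahydro-1-benzoxepine-6-carboxylate | COC(=O)[C@@H]1C(=C)CC[C@@H]2OC(C)(C)[C@@H](O)CC[C@@]12C
F5 | step 17 | (3S)-2,3-epoxide of 23 (epoxy silyl ether) | CC1(C)O[C@H]1CC[C@]1(C)[C@@H](O[Si](C)(C)C(C)(C)C)CC[C@@](C)(OC(C)=O)[C@H]1CC[C@@H]1[C@@](C)(OC(C)=O)CC[C@@H]2OC(C)(C)C(=O)CC[C@@]12C
F6 | step 17 | 3-O-trimethylsilyl ether of 26 | CC(=O)O[C@]1(C)CC[C@@H]2OC(C)(C)[C@@H](O[Si](C)(C)C)CC[C@@]2(C)[C@@H]1CC[C@H]1[C@]2(C)CCC(=O)C(C)(C)O[C@H]2CC[C@]1(C)OC(C)=O
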